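The cyclopentane ring (C1, C2, C3, C3a, C8a; azulene numbering) is disconnected as a (3+2) union: the oxygenated C1 next to quaternary C8a is read as an enol ether C1=C8a, and C2–C3–C3a as an alkenyl carbene whose acceptor is the future C4. C4 is tied as a temporary δ-lactone to O–C7, so the precursor is one acyclic diazo ester. In one flask, rhodium-carbene cyclopropanation and alkenylcyclopropane 1,3-shift forge C3a–C8a and C1–C2 and set C8a and C1; the resulting conjugated lactone alkene installs the C3 carbinol. The lactone is later transposed and replaced by the C5=C6 bridge of the seven-membered ring by ring-closing metathesis.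

Key step: step 7

Remark on labels: C1–C8a are the azulene locants of the target (C1 OAc, C3 tertiary carbinol, C4 aroate, C7 ketone, C8a methyl); "future C…" refers to them.
Remark: the enantiomer of Rh2(DOSP)4 in step 7 is chosen to give cyclopropane 10 as drawn.

Step 1
Reactants: 1 tert-butyl(but-3-yn-1-yloxy)dimethylsilane
Product: 3 (E)-tert-butyl[(4-iodo-3-methylbut-3-en-1-yl)oxy]dimethylsilane, via alkenylalane 2 (not isolated)
Conditions: Me3Al, Cp2ZrCl2 (20 mol %), CH2Cl2, 0 → 25 °C; then I2, THF, −30 °C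
Reagents that add atoms: trimethylaluminium C[Al](C)C; iodine II
Why: Negishi zirconium-catalysed carboalumination adds CH3 and Al syn across the terminal alkyne with CH3 at the internal carbon, and iodinolysis of the C–Al bond with retention gives the (E)-iodide in which I is cis to CH3.

Step 2
Reactants: 3 (E)-tert-butyl[(4-iodo-3-methylbut-3-en-1-yl)oxy]dimethylsilane
Product: 4 (E)-tert-butyl({4-[(4-methoxybenzyl)oxy]-3-methylbut-3-en-1-yl}oxy)dimethylsilane
Conditions: CuI (10 mol %), 3,4,7,8-tetramethyl-1,10-phenanthroline (20 mol %), Cs2CO3, 4-MeOC6H4CH2OH, toluene, 80 °C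
Reagents that add atoms: 4-methoxybenzyl alcohol COc1ccc(CO)cc1
Why: Ullmann-type copper-catalysed C–O coupling of an alkenyl iodide with a primary alcohol proceeds with retention of the alkene geometry, so the ether oxygen stays cis to CH3.

Step 3
Reactants: 4 (E)-tert-butyl({4-[(4-methoxybenzyl)oxy]-3-methylbut-3-en-1-yl}oxy)dimethylsilane
Product: 5 (E)-4-[(4-methoxybenzyl)oxy]-3-methylbut-3-en-1-ol
Conditions: Bu4NF, THF, 0 → 25 °C
Reagents that add atoms: none
Why: Fluoride-mediated desilylation of the primary silyl ether is non-acidic and leaves the acid-labile enol ether untouched.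

Step 4
Reactants: 6 diketene (4-methylideneoxetan-2-one)
Product: 7 4-methyl-3-methylidenepentanoic acid
Conditions: i-PrMgCl, NiCl2(dppp) (3 mol %), THF, −40 → 0 °C; then aq. HCl
Reagents that add atoms: isopropylmagnesium chloride CC(C)[Mg]Cl
Why: Nickel-catalysed Kumada-type cross-coupling of i-PrMgCl with the alkenyl C–O bond of diketene opens the β-lactone to the 3-substituted but-3-enoate, the bidentate dppp ligand suppressing isomerisation of the secondary alkyl group.

Step 5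
Reactants: 5 (E)-4-[(4-methoxybenzyl)oxy]-3-methylbut-3-en-1-ol; 7 4-methyl-3-methylidenepentanoic acid
Product: 8 (E)-4-[(4-methoxybenzyl)oxy]-3-methylbut-3-en-1-yl 4-methyl-3-methylidenepentanoate
Conditions: EDC·HCl, DMAP (10 mol %), CH2Cl2, 0 °C
Reagents that add atoms: none
Why: Steglich carbodiimide esterification at 0 °C with only catalytic DMAP joins the two fragments without conjugating the β,γ-unsaturated acid or hydrolysing the enol ether.

Step 6
Reactants: 8 (E)-4-[(4-methoxybenzyl)oxy]-3-methylbut-3-en-1-yl 4-methyl-3-methylidenepentanoate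
Product: 9 (E)-4-[(4-methoxybenzyl)oxy]-3-methylbut-3-en-1-yl 2-diazo-4-methyl-3-methylidenepentanoate
Conditions: p-ABSA, DBU, MeCN, 0 °C
Reagents that add atoms: 4-acetamidobenzenesulfonyl azide CC(=O)Nc1ccc(cc1)S(=O)(=O)N=[N+]=[N-]
Why: Regitz diazo transfer to the methylene activated by both the ester and the alkene is the standard entry to alkenyldiazoacetates, and the product is kept cold and used at once to avoid electrocyclisation to a pyrazole.

Step 7
Reactants: 9 (E)-4-[(4-methoxybenzyl)oxy]-3-methylbut-3-en-1-yl 2-diazo-4-methyl-3-methylidenepentanoate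
Product: 11 (4aS,5S)-5-[(4-methoxybenzyl)oxy]-4a-methyl-7-(propan-2-yl)-4,4a,5,6-tetrahydrocyclopenta[c]pyran-1(3H)-one, via cyclopropane 10 (not isolated)
Conditions: Rh2(DOSP)4 (1 mol %, using the enantiomer that gives 10), hexanes–CH2Cl2, −40 → 25 °C (slow addition of 9); then Et2AlCl (1.1 equiv), −78 °C, same flask
Reagents that add atoms: none
Why: Nitrogen loss from 9 gives a donor/acceptor rhodium alkenylcarbene that cyclopropanates its own electron-rich enol ether, forming C3a–C8a (and the sacrificial C3a–C1 bond) in 10; Et2AlCl, bound to the lactone carbonyl, then ionises the donor–acceptor bond C3a–C1 to an aluminium dienolate/oxocarbenium ion pair that recloses at the alkene terminus, forming C1–C2. The closest known reaction type is the formal (3+2) annulation of alkenyldiazoacetates with vinyl ethers by cyclopropanation and Lewis-acid-promoted alkenylcyclopropane-to-cyclopentene 1,3-shift, here run intramolecularly. The δ-lactone ring closes in a 6-exo sense by carbene addition across the tethered alkene (cis-fused bicyclo[4.1.0] unit), and the cyclopentene closes by suprafacial migration of C1 from C3a to C2, formally a 5-endo attack of the dienolate terminus on the oxocarbenium carbon within the ion pair. C8a is set in the cyclopropanation by the chiral prolinate ligands of the catalyst (choice of the enantiotopic alkene face), and C1 follows from the (E)-enol ether, which places OPMB cis to CH3 and to the alkenyl group in 10, and from retention at the migrating carbon. The step needs cyclopropanation to outrun allylic C–H insertion and pyrazole formation, which the nucleophilic trisubstituted enol ether in a six-ring-forming tether and slow addition should secure, and C- rather than O-closure of the ion pair, which is secured because only C-closure gives the stable conjugated lactone.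

Step 8
Reactants: 11 (4aS,5S)-5-[(4-methoxybenzyl)oxy]-4a-methyl-7-(propan-2-yl)-4,4a,5,6-tetrahydrocyclopenta[c]pyran-1(3H)-one
Product: 12 (4aS,5S)-5-hydroxy-4a-methyl-7-(propan-2-yl)-4,4a,5,6-tetrahydrocyclopenta[c]pyran-1(3H)-one
Conditions: DDQ, CH2Cl2–pH 7 buffer, 0 °C
Reagents that add atoms: none
Why: Oxidative cleavage of the p-methoxybenzyl ether by DDQ (hydride abstraction, then hydrolysis of the oxocarbenium ion) frees the secondary alcohol without touching the conjugated tetrasubstituted alkene or the lactone.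

Step 9
Reactants: 12 (4aS,5S)-5-hydroxy-4a-methyl-7-(propan-2-yl)-4,4a,5,6-tetrahydrocyclopenta[c]pyran-1(3H)-one
Product: 13 (4aR,5S,7S,7aS)-7,7a-epoxy-5-hydroxy-4a-methyl-7-(propan-2-yl)hexahydrocyclopenta[c]pyran-1(3H)-one (epoxide oxygen cis to OH and to the angular CH3)
Conditions: m-CPBA, NaHCO3, CH2Cl2, 0 → 25 °C
Reagents that add atoms: 3-chloroperbenzoic acid OOC(=O)c1cccc(Cl)c1
Why: Henbest hydroxyl-directed peracid epoxidation, in which the homoallylic hydroxyl of this cyclopent-3-enol hydrogen-bonds the peracid and delivers oxygen to the alkene face cis to OH and CH3, the tetrasubstituted alkene remaining nucleophilic enough despite conjugation to the lactone.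

Step 10
Reactants: 13 (4aR,5S,7S,7aS)-7,7a-epoxy-5-hydroxy-4a-methyl-7-(propan-2-yl)hexahydrocyclopenta[c]pyran-1(3H)-one
Product: 14 (4aR,5S,7S,7aS)-7,7a-epoxy-4a-methyl-7-(propan-2-yl)-5-[(triethylsilyl)oxy]hexahydrocyclopenta[c]pyran-1(3H)-one
Conditions: Et3SiCl, imidazole, DMF, 0 °C
Reagents that add atoms: chlorotriethylsilane CC[Si](Cl)(CC)CC
Why: Silylation of the only free hydroxyl protects it for the organometallic steps and adds bulk to the face that must stay closed in the next step.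

Step 11
Reactants: 14 (4aR,5S,7S,7aS)-7,7a-epoxy-4a-methyl-7-(propan-2-yl)-5-[(triethylsilyl)oxy]hexahydrocyclopenta[c]pyran-1(3H)-one
Product: 15 (4aS,5S,7S,7aS)-7-hydroxy-4a-methyl-7-(propan-2-yl)-5-[(triethylsilyl)oxy]hexahydrocyclopenta[c]pyran-1(3H)-one (trans ring fusion)
Conditions: SmI2 (2.5 equiv), THF–MeOH, −78 °C
Reagents that add atoms: none
Why: Molander-type SmI2 reduction of an α,β-epoxy ester cleaves the Cα–O bond by two single-electron transfers to the tertiary β-alkoxide and a trivalent samarium enolate, whose kinetic protonation at C7a (future C3a) from the face opposite the angular CH3, the samarium alkoxide and the OSiEt3 group should set the trans ring fusion.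

Step 12
Reactants: 15 (4aS,5S,7S,7aS)-7-hydroxy-4a-methyl-7-(propan-2-yl)-5-[(triethylsilyl)oxy]hexahydrocyclopenta[c]pyran-1(3H)-one
Product: 17 (1S,2R,3S,4S)-2-[(1R)-1-hydroxyprop-2-en-1-yl]-3-(2-hydroxyethyl)-3-methyl-1-(propan-2-yl)-4-[(triethylsilyl)oxy]cyclopentan-1-ol, via lactol 16 (not isolated)
Conditions: i-Bu2AlH (2.2 equiv), CH2Cl2, −78 °C; then CH2=CHMgBr (5 equiv), THF, −78 → 0 °C
Reagents that add atoms: vinylmagnesium bromide C=C[Mg]Br
Why: Partial reduction of the δ-lactone gives a lactolate that releases the β-alkoxy aldehyde, and CH2=CHMgBr adds to its six-membered chelate (Cram-chelate control by the tertiary alkoxide) from the face remote from the axial ring CH2, setting the (R)-carbinol of the future C4.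

Step 13
Reactants: 17 (1S,2R,3S,4S)-2-[(1R)-1-hydroxyprop-2-en-1-yl]-3-(2-hydroxyethyl)-3-methyl-1-(propan-2-yl)-4-[(triethylsilyl)oxy]cyclopentan-1-ol
Product: 19 (1R,4aS,5S,7S,7aR)-1-ethenyl-7-hydroxy-4a-methyl-7-(propan-2-yl)-5-[(triethylsilyl)oxy]hexahydrocyclopenta[c]pyran-3(1H)-one, via lactol 18 (not isolated)
Conditions: TEMPO (20 mol %), PhI(OAc)2 (2.5 equiv), CH2Cl2, 25 °C
Reagents that add atoms: none
Why: The oxoammonium ion from TEMPO oxidises only the unhindered primary alcohol, the aldehyde is trapped by the allylic hydroxyl as a δ-lactol that is oxidised further, so this oxidative lactonisation masks the C4 oxygen and moves the lactone carbonyl to the future C7.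

Step 14
Reactants: 19 (1R,4aS,5S,7S,7aR)-1-ethenyl-7-hydroxy-4a-methyl-7-(propan-2-yl)-5-[(triethylsilyl)oxy]hexahydrocyclopenta[c]pyran-3(1H)-one
Product: 20 (1S,2R,3S,4S)-2-[(1R)-1-hydroxyprop-2-en-1-yl]-3-methyl-3-(3-methyl-2-oxobut-3-en-1-yl)-1-(propan-2-yl)-4-[(triethylsilyl)oxy]cyclopentan-1-ol
Conditions: CH2=C(CH3)MgBr (3 equiv), THF, −78 → −40 °C; aq. NH4Cl
Reagents that add atoms: isopropenylmagnesium bromide CC(=C)[Mg]Br
Why: Addition of an alkenylmagnesium halide to a δ-lactone stops at the magnesium hemiketal at low temperature, which on work-up opens to the isopropenyl ketone and frees the allylic hydroxyl.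

Step 15
Reactants: 20 (1S,2R,3S,4S)-2-[(1R)-1-hydroxyprop-2-en-1-yl]-3-methyl-3-(3-methyl-2-oxobut-3-en-1-yl)-1-(propan-2-yl)-4-[(triethylsilyl)oxy]cyclopentan-1-ol; 21 4-[(tert-butyldimethylsilyl)oxy]benzoic acid
Product: 22 (1R)-1-[(1R,2S,4S,5S)-2-hydroxy-5-methyl-5-(3-methyl-2-oxobut-3-en-1-yl)-2-(propan-2-yl)-4-[(triethylsilyl)oxy]cyclopentyl]prop-2-en-1-yl 4-[(tert-butyldimethylsilyl)oxy]benzoate
Conditions: EDC·HCl, DMAP, CH2Cl2, 25 °C
Reagents that add atoms: none
Why: Steglich esterification acylates the secondary allylic alcohol while the tertiary alcohol is inert, with retention at the carbinol carbon because its C–O bond is not touched.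

Step 16
Reactants: 22 (1R)-1-[(1R,2S,4S,5S)-2-hydroxy-5-methyl-5-(3-methyl-2-oxobut-3-en-1-yl)-2-(propan-2-yl)-4-[(triethylsilyl)oxy]cyclopentyl]prop-2-en-1-yl 4-[(tert-butyldimethylsilyl)oxy]benzoate
Product: 23 (1S,3S,3aR,4R,8aS)-3-hydroxy-6,8a-dimethyl-7-oxo-3-(propan-2-yl)-1-[(triethylsilyl)oxy]-1,2,3,3a,4,7,8,8a-octahydroazulen-4-yl 4-[(tert-butyldimethylsilyl)oxy]benzoate
Conditions: second-generation Hoveyda–Grubbs catalyst (5 mol %), toluene, 80 °C
Reagents that add atoms: none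
Why: Ring-closing metathesis between the vinyl group and the 1,1-disubstituted alkene of the enone closes the seven-membered ring as the trisubstituted cycloheptenone with loss of ethene, the two chains sitting on adjacent ring carbons.

Step 17
Reactants: 23 (1S,3S,3aR,4R,8aS)-3-hydroxy-6,8a-dimethyl-7-oxo-3-(propan-2-yl)-1-[(triethylsilyl)oxy]-1,2,3,3a,4,7,8,8a-octahydroazulen-4-yl 4-[(tert-butyldimethylsilyl)oxy]benzoate
Product: 24 (1S,3S,3aR,4R,8aS)-1,3-dihydroxy-6,8a-dimethyl-7-oxo-3-(propan-2-yl)-1,2,3,3a,4,7,8,8a-octahydroazulen-4-yl 4-[(tert-butyldimethylsilyl)oxy]benzoate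
Conditions: PPTS, MeOH, 25 °C
Reagents that add atoms: none
Why: Acid-catalysed methanolysis removes the alkyl triethylsilyl ether selectively, since aryl tert-butyldimethylsilyl ethers are stable to mild acid.

Step 18
Reactants: 24 (1S,3S,3aR,4R,8aS)-1,3-dihydroxy-6,8a-dimethyl-7-oxo-3-(propan-2-yl)-1,2,3,3a,4,7,8,8a-octahydroazulen-4-yl 4-[(tert-butyldimethylsilyl)oxy]benzoate
Product: 25 (1S,3S,3aR,4R,8aS)-1-acetoxy-3-hydroxy-6,8a-dimethyl-7-oxo-3-(propan-2-yl)-1,2,3,3a,4,7,8,8a-octahydroazulen-4-yl 4-[(tert-butyldimethylsilyl)oxy]benzoate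
Conditions: Ac2O, pyridine, DMAP (cat.), CH2Cl2, 0 → 25 °C
Reagents that add atoms: acetic anhydride CC(=O)OC(C)=O
Why: Acetylation under nucleophilic catalysis takes place at the secondary hydroxyl only, the tertiary C3 hydroxyl being too hindered.

Step 19
Reactants: 25 (1S,3S,3aR,4R,8aS)-1-acetoxy-3-hydroxy-6,8a-dimethyl-7-oxo-3-(propan-2-yl)-1,2,3,3a,4,7,8,8a-octahydroazulen-4-yl 4-[(tert-butyldimethylsilyl)oxy]benzoate
Product: 26 (1S,3S,3aR,4R,8aS)-1-acetoxy-3-hydroxy-6,8a-dimethyl-7-oxo-3-(propan-2-yl)-1,2,3,3a,4,7,8,8a-octahydroazulen-4-yl 4-hydroxybenzoate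
Conditions: Bu4NF, AcOH, THF, 0 °C
Reagents that add atoms: none
Why: Buffered fluoride cleaves the aryl silyl ether within minutes and leaves the acetate, the aroate and the enone intact.

Compound list
1 | tert-butyl(but-3-yn-1-yloxy)dimethylsilane | C#CCCO[Si](C)(C)C(C)(C)C | starting material
2 | (E)-{4-[(tert-butyldimethylsilyl)oxy]-2-methylbut-1-en-1-yl}dimethylalane | C[Al](C)/C=C(\C)CCO[Si](C)(C)C(C)(C)C | intermediate
3 | (E)-tert-butyl[(4-iodo-3-methylbut-3-en-1-yl)oxy]dimethylsilane | I/C=C(\C)CCO[Si](C)(C)C(C)(C)C | intermediate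
4 | (E)-tert-butyl({4-[(4-methoxybenzyl)oxy]-3-methylbut-3-en-1-yl}oxy)dimethylsilane | COc1ccc(CO/C=C(\C)CCO[Si](C)(C)C(C)(C)C)cc1 | intermediate
5 | (E)-4-[(4-methoxybenzyl)oxy]-3-methylbut-3-en-1-ol | COc1ccc(CO/C=C(\C)CCO)cc1 | intermediate
6 | diketene (4-methylideneoxetan-2-one) | C=C1CC(=O)O1 | starting material
7 | 4-methyl-3-methylidenepentanoic acid | CC(C)C(=C)CC(=O)O | intermediate
8 | (E)-4-[(4-methoxybenzyl)oxy]-3-methylbut-3-en-1-yl 4-methyl-3-methylidenepentanoate | CC(C)C(=C)CC(=O)OCC/C(C)=C/OCc1ccc(OC)cc1 | intermediate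
9 | (E)-4-[(4-methoxybenzyl)oxy]-3-methylbut-3-en-1-yl 2-diazo-4-methyl-3-methylidenepentanoate | CC(C)C(=C)C(=[N+]=[N-])C(=O)OCC/C(C)=C/OCc1ccc(OC)cc1 | intermediate
10 | (1R,6S,7R)-7-[(4-methoxybenzyl)oxy]-6-methyl-1-(3-methylbut-1-en-2-yl)-3-oxabicyclo[4.1.0]heptan-2-one | O=C1OCC[C@]2(C)[C@@H](OCc3ccc(OC)cc3)[C@]12C(=C)C(C)C | intermediate
11 | (4aS,5S)-5-[(4-methoxybenzyl)oxy]-4a-methyl-7-(propan-2-yl)-4,4a,5,6-tetrahydrocyclopenta[c]pyran-1(3H)-one | COc1ccc(CO[C@H]2CC(C(C)C)=C3C(=O)OCC[C@]23C)cc1 | intermediate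
12 | (4aS,5S)-5-hydroxy-4a-methyl-7-(propan-2-yl)-4,4a,5,6-tetrahydrocyclopenta[c]pyran-1(3H)-one | O[C@H]1CC(C(C)C)=C2C(=O)OCC[C@]12C | intermediate
13 | (4aR,5S,7S,7aS)-7,7a-epoxy-5-hydroxy-4a-methyl-7-(propan-2-yl)hexahydrocyclopenta[c]pyran-1(3H)-one | O[C@H]1C[C@@]2(C(C)C)O[C@]23C(=O)OCC[C@]13C | intermediate
14 | (4aR,5S,7S,7aS)-7,7a-epoxy-4a-methyl-7-(propan-2-yl)-5-[(triethylsilyl)oxy]hexahydrocyclopenta[c]pyran-1(3H)-one | CC[Si](CC)(CC)O[C@H]1C[C@@]2(C(C)C)O[C@]23C(=O)OCC[C@]13C | intermediate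
15 | (4aS,5S,7S,7aS)-7-hydroxy-4a-methyl-7-(propan-2-yl)-5-[(triethylsilyl)oxy]hexahydrocyclopenta[c]pyran-1(3H)-one | CC[Si](CC)(CC)O[C@H]1C[C@](O)(C(C)C)[C@H]2C(=O)OCC[C@]12C | intermediate
16 | (4aS,5S,7S,7aS)-4a-methyl-7-(propan-2-yl)-5-[(triethylsilyl)oxy]octahydrocyclopenta[c]pyran-1,7-diol (lactol of 15, anomeric mixture) | CC[Si](CC)(CC)O[C@H]1C[C@](O)(C(C)C)[C@H]2C(O)OCC[C@]12C | intermediate
17 | (1S,2R,3S,4S)-2-[(1R)-1-hydroxyprop-2-en-1-yl]-3-(2-hydroxyethyl)-3-methyl-1-(propan-2-yl)-4-[(triethylsilyl)oxy]cyclopentan-1-ol | CC[Si](CC)(CC)O[C@H]1C[C@](O)(C(C)C)[C@@H]([C@H](O)C=C)[C@]1(C)CCO | intermediate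
18 | (1R,4aS,5S,7S,7aR)-1-ethenyl-4a-methyl-7-(propan-2-yl)-5-[(triethylsilyl)oxy]octahydrocyclopenta[c]pyran-3,7-diol (lactol of 19, anomeric mixture) | CC[Si](CC)(CC)O[C@H]1C[C@](O)(C(C)C)[C@H]2[C@@H](C=C)OC(O)C[C@]12C | intermediate
19 | (1R,4aS,5S,7S,7aR)-1-ethenyl-7-hydroxy-4a-methyl-7-(propan-2-yl)-5-[(triethylsilyl)oxy]hexahydrocyclopenta[c]pyran-3(1H)-one | CC[Si](CC)(CC)O[C@H]1C[C@](O)(C(C)C)[C@H]2[C@@H](C=C)OC(=O)C[C@]12C | intermediate
20 | (1S,2R,3S,4S)-2-[(1R)-1-hydroxyprop-2-en-1-yl]-3-methyl-3-(3-methyl-2-oxobut-3-en-1-yl)-1-(propan-2-yl)-4-[(triethylsilyl)oxy]cyclopentan-1-ol | CC[Si](CC)(CC)O[C@H]1C[C@](O)(C(C)C)[C@@H]([C@H](O)C=C)[C@]1(C)CC(=O)C(C)=C | intermediate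
21 | 4-[(tert-butyldimethylsilyl)oxy]benzoic acid | CC(C)(C)[Si](C)(C)Oc1ccc(C(=O)O)cc1 | starting material
22 | (1R)-1-[(1R,2S,4S,5S)-2-hydroxy-5-methyl-5-(3-methyl-2-oxobut-3-en-1-yl)-2-(propan-2-yl)-4-[(triethylsilyl)oxy]cyclopentyl]prop-2-en-1-yl 4-[(tert-butyldimethylsilyl)oxy]benzoate | CC[Si](CC)(CC)O[C@H]1C[C@](O)(C(C)C)[C@@H]([C@H](OC(=O)c2ccc(O[Si](C)(C)C(C)(C)C)cc2)C=C)[C@]1(C)CC(=O)C(C)=C | intermediate
23 | (1S,3S,3aR,4R,8aS)-3-hydroxy-6,8a-dimethyl-7-oxo-3-(propan-2-yl)-1-[(triethylsilyl)oxy]-1,2,3,3a,4,7,8,8a-octahydroazulen-4-yl 4-[(tert-butyldimethylsilyl)oxy]benzoate | CC[Si](CC)(CC)O[C@H]1C[C@](O)(C(C)C)[C@H]2[C@H](OC(=O)c3ccc(O[Si](C)(C)C(C)(C)C)cc3)C=C(C)C(=O)C[C@]12C | intermediate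
24 | (1S,3S,3aR,4R,8aS)-1,3-dihydroxy-6,8a-dimethyl-7-oxo-3-(propan-2-yl)-1,2,3,3a,4,7,8,8a-octahydroazulen-4-yl 4-[(tert-butyldimethylsilyl)oxy]benzoate | O[C@H]1C[C@](O)(C(C)C)[C@H]2[C@H](OC(=O)c3ccc(O[Si](C)(C)C(C)(C)C)cc3)C=C(C)C(=O)C[C@]12C | intermediate
25 | (1S,3S,3aR,4R,8aS)-1-acetoxy-3-hydroxy-6,8a-dimethyl-7-oxo-3-(propan-2-yl)-1,2,3,3a,4,7,8,8a-octahydroazulen-4-yl 4-[(tert-butyldimethylsilyl)oxy]benzoate | CC(=O)O[C@H]1C[C@](O)(C(C)C)[C@H]2[C@H](OC(=O)c3ccc(O[Si](C)(C)C(C)(C)C)cc3)C=C(C)C(=O)C[C@]12C | intermediate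
26 | (1S,3S,3aR,4R,8aS)-1-acetoxy-3-hydroxy-6,8a-dimethyl-7-oxo-3-(propan-2-yl)-1,2,3,3a,4,7,8,8a-octahydroazulen-4-yl 4-hydroxybenzoate | CC(=O)O[C@H]1C[C@](O)(C(C)C)[C@H]2[C@H](OC(=O)c3ccc(O)cc3)C=C(C)C(=O)C[C@]12C | target

Total step count: 19. Longest linear sequence: 18 steps (steps 1–3 and 5–19, from 1 to 26).

Steps most likely to fail

1. Step 7. The intramolecular carbene transfer may show too little enantiofacial discrimination, may be diverted to C–H insertion or pyrazole formation, or the ion pair may live long enough to lose the C1 configuration. Fallback, setting out from 4 and 7 and returning at 11: acid 7 is esterified (Me3SiCHN2, MeOH) to methyl 4-methyl-3-methylidenepentanoate F1 and converted (p-ABSA, DBU) into methyl 2-diazo-4-methyl-3-methylidenepentanoate F2. Intermolecular cyclopropanation of silyl ether 4 with F2 under Rh2(DOSP)4 (its enantiomer chosen for the drawn configuration of F3) in pentane at −78 °C, the well-studied intermolecular mode, gives the isolable methyl (1R,2S,3R)-2-{2-[(tert-butyldimethylsilyl)oxy]ethyl}-3-[(4-methoxybenzyl)oxy]-2-methyl-1-(3-methylbut-1-en-2-yl)cyclopropane-1-carboxylate F3, which can be purified and checked. Et2AlCl at −78 °C rearranges it to methyl (4S,5S)-5-{2-[(tert-butyldimethylsilyl)oxy]ethyl}-4-[(4-methoxybenzyl)oxy]-5-methyl-2-(propan-2-yl)cyclopent-1-ene-1-carboxylate F4. Bu4NF then gives methyl (4S,5S)-5-(2-hydroxyethyl)-4-[(4-methoxybenzyl)oxy]-5-methyl-2-(propan-2-yl)cyclopent-1-ene-1-carboxylate F5, which lactonises (PPTS, toluene, 80 °C) to 11.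

2. Step 9. Oxygen transfer to the lactone-conjugated alkene may be slow and the hydrogen-bond direction too weak, giving poor facial selectivity. Fallback, from 12 back to 15: hydrogen-bond-directed syn dihydroxylation with OsO4·TMEDA (CH2Cl2, −78 °C) gives (4aR,5S,7S,7aS)-5,7,7a-trihydroxy-4a-methyl-7-(propan-2-yl)hexahydrocyclopenta[c]pyran-1(3H)-one F6. Silylation of the secondary hydroxyl (Et3SiCl, imidazole) gives (4aR,5S,7S,7aS)-7,7a-dihydroxy-4a-methyl-7-(propan-2-yl)-5-[(triethylsilyl)oxy]hexahydrocyclopenta[c]pyran-1(3H)-one F7. Reductive removal of the hydroxyl α to the lactone carbonyl (SmI2, HMPA, pivalic acid, THF) then gives 15.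

3. Step 11. Protonation of the enolate may occur on the wrong face, or the product may epimerise, giving the cis-fused lactone. Fallback, from 14 back to 15: the crude reduction product, containing (4aS,5S,7S,7aR)-7-hydroxy-4a-methyl-7-(propan-2-yl)-5-[(triethylsilyl)oxy]hexahydrocyclopenta[c]pyran-1(3H)-one F8, is opened with NaOMe in MeOH. This also equilibrates the now monocyclic ester centre, and should give methyl (1S,2S,4S,5S)-2-hydroxy-5-(2-hydroxyethyl)-5-methyl-2-(propan-2-yl)-4-[(triethylsilyl)oxy]cyclopentane-1-carboxylate F9, in which the ester is trans to the isopropyl and hydroxyethyl groups and hydrogen-bonded to the cis tertiary hydroxyl. F9 is relactonised (PPTS, toluene, 80 °C) to 15.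

Further compounds
F1 | step 7 | methyl 4-methyl-3-methylidenepentanoate | CC(C)C(=C)CC(=O)OC
F2 | step 7 | methyl 2-diazo-4-methyl-3-methylidenepentanoate | CC(C)C(=C)C(=[N+]=[N-])C(=O)OC
F3 | step 7 | methyl (1R,2S,3R)-2-{2-[(tert-butyldimethylsilyl)oxy]ethyl}-3-[(4-methoxybenzyl)oxy]-2-methyl-1-(3-methylbut-1-en-2-yl)cyclopropane-1-carboxylate | COC(=O)[C@@]1(C(=C)C(C)C)[C@H](OCc2ccc(OC)cc2)[C@@]1(C)CCO[Si](C)(C)C(C)(C)C
F4 | step 7 | methyl (4S,5S)-5-{2-[(tert-butyldimethylsilyl)oxy]ethyl}-4-[(4-methoxybenzyl)oxy]-5-methyl-2-(propan-2-yl)cyclopent-1-ene-1-carboxylate | COC(=O)C1=C(C(C)C)C[C@H](OCc2ccc(OC)cc2)[C@@]1(C)CCO[Si](C)(C)C(C)(C)C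
F5 | step 7 | methyl (4S,5S)-5-(2-hydroxyethyl)-4-[(4-methoxybenzyl)oxy]-5-methyl-2-(propan-2-yl)cyclopent-1-ene-1-carboxylate | COC(=O)C1=C(C(C)C)C[C@H](OCc2ccc(OC)cc2)[C@@]1(C)CCO
F6 | step 9 | (4aR,5S,7S,7aS)-5,7,7a-trihydroxy-4a-methyl-7-(propan-2-yl)hexahydrocyclopenta[c]pyran-1(3H)-one | O[C@H]1C[C@](O)(C(C)C)[C@]2(O)C(=O)OCC[C@]12C
F7 | step 9 | (4aR,5S,7S,7aS)-7,7a-dihydroxy-4a-methyl-7-(propan-2-yl)-5-[(triethylsilyl)oxy]hexahydrocyclopenta[c]pyran-1(3H)-one | CC[Si](CC)(CC)O[C@H]1C[C@](O)(C(C)C)[C@]2(O)C(=O)OCC[C@]12C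
F8 | step 11 | (4aS,5S,7S,7aR)-7-hydroxy-4a-methyl-7-(propan-2-yl)-5-[(triethylsilyl)oxy]hexahydrocyclopenta[c]pyran-1(3H)-one | CC[Si](CC)(CC)O[C@H]1C[C@](O)(C(C)C)[C@@H]2C(=O)OCC[C@]12C
F9 | step 11 | methyl (1S,2S,4S,5S)-2-hydroxy-5-(2-hydroxyethyl)-5-methyl-2-(propan-2-yl)-4-[(triethylsilyl)oxy]cyclopentane-1-carboxylate | CC[Si](CC)(CC)O[C@H]1C[C@](O)(C(C)C)[C@@H](C(=O)OC)[C@]1(C)CCO
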